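**Retrosynthetic overview**

- The strategy rests on ring D (N5–C12b–C13–C13a–C4a): C13 is a benzylic carbon that carries the methyl oxalyl group, and C12b lies between N5 and C12a at the oxidation level of an amide carbon. The C12b–C13 bond is therefore cut last, in the sense of a Madelung condensation.
- This leads back to a 2-aryl-β-carbolin-1-one whose N-aryl ring (ring E) carries an ortho CH2–CO–CO2Me arm; every oxidation level of the target is already present in it.
- The pyruvate arm comes from an aryl aldehyde by Horner–Wadsworth–Emmons olefination with an α-methoxyphosphonoacetate and enol ether hydrolysis.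
- The N5–C4a bond comes from SNAr of the pyridone nitrogen on 4-bromo-2-fluorobenzaldehyde. Rings A/B/C are bought as tetrahydro-β-carbolin-1-one and dehydrogenated; ring E is bought with the aldehyde; ring D is the only ring made, and it is made last.
- N12–H stays unprotected throughout: a group on N12 would clash with the C13 substituent in the bay, and the free N–H can hydrogen-bond to the C13 ketone.

Key step: step 5

Remark: the target has no stereocentre and no configurationally stable axis, so it is achiral and no enantiocontrol is required.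

**Route**

Step 1
Reactants: 1 2,3,4,9-tetrahydro-1H-pyrido[3,4-b]indol-1-one
Product: 2 2,9-dihydro-1H-pyrido[3,4-b]indol-1-one (β-carbolin-1-one)
Conditions: DDQ (1.2 equiv), dry 1,4-dioxane, reflux
Reagents that add atoms: none
Why: DDQ dehydrogenation, in which hydride abstraction from C4 (benzylic to the indole) and loss of the C3 proton give the aromatic 2-pyridone, while dry solvent keeps water from trapping the C4 cation.

Step 2
Reactants: 2 2,9-dihydro-1H-pyrido[3,4-b]indol-1-one; 3 4-bromo-2-fluorobenzaldehyde
Product: 4 4-bromo-2-(1-oxo-1,9-dihydro-2H-pyrido[3,4-b]indol-2-yl)benzaldehyde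
Conditions: 3 (1.05 equiv), K2CO3 (1.5 equiv), DMF, 80–90 °C
Reagents that add atoms: none
Why: Nucleophilic aromatic substitution (SNAr), in which carbonate should ionise the more acidic pyridone N2–H rather than the 2-acylindole-type N9–H, the pyridonate attacks through nitrogen at the carbon ortho to the formyl group, and fluoride leaves far faster than the bromide para to CHO (element effect).

Step 3
Reactants: 4 4-bromo-2-(1-oxo-1,9-dihydro-2H-pyrido[3,4-b]indol-2-yl)benzaldehyde; 5 methyl 2-(dimethoxyphosphoryl)-2-methoxyacetate
Product: 6 methyl 3-[4-bromo-2-(1-oxo-1,9-dihydro-2H-pyrido[3,4-b]indol-2-yl)phenyl]-2-methoxyprop-2-enoate (E/Z mixture, used as such)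
Conditions: 5 (2.3 equiv), LiHMDS (2.2 equiv), THF, −78 °C to rt; aq NH4Cl
Reagents that add atoms: none
Why: Horner–Wadsworth–Emmons olefination of the aryl aldehyde with the α-methoxyphosphonate anion, used in excess because one equivalent is consumed by N9–H, should give the 2-methoxyacrylate, whose geometry does not matter because both isomers converge in step 4.

Step 4
Reactants: 6 methyl 3-[4-bromo-2-(1-oxo-1,9-dihydro-2H-pyrido[3,4-b]indol-2-yl)phenyl]-2-methoxyprop-2-enoate
Product: 7 methyl 3-[4-bromo-2-(1-oxo-1,9-dihydro-2H-pyrido[3,4-b]indol-2-yl)phenyl]-2-oxopropanoate (keto/enol mixture)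
Conditions: 3 M aq HCl, 1,4-dioxane, 60 °C; dried azeotropically before step 5
Reagents that add atoms: water, O
Why: Acid-catalysed enol ether hydrolysis, in which protonation at the benzylic carbon, addition of water to the oxocarbenium ion and loss of methanol unmask the α-keto ester under conditions that the methyl ester, the pyridone and the aryl bromide should tolerate.

Step 5
Reactants: 7 methyl 3-[4-bromo-2-(1-oxo-1,9-dihydro-2H-pyrido[3,4-b]indol-2-yl)phenyl]-2-oxopropanoate
Product: 10 methyl 2-(3-bromo-12H-pyrido[1,2-a:3,4-b']diindol-13-yl)-2-oxoacetate, via 1-triflyloxy-β-carbolin-2-ium triflate 8 (not isolated), via 13H-pyridodiindol-5-ium triflate 9 (not isolated)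
Conditions: Tf2O (1.1 equiv), 2-chloropyridine (2.5 equiv), CH2Cl2, −78 °C to rt; aq NaHCO3
Reagents that add atoms: none
Why: Proposed new method: Tf2O should sulfonylate the pyridone oxygen of 7 to give the 1-triflyloxy-β-carbolin-2-ium ion 8, whose C12b is strongly electrophilic; the pyruvate enol then adds through its benzylic carbon C13, triflate is expelled to give the 13H-diindolium ion 9, and loss of the doubly activated C13–H makes ring D aromatic and the molecule neutral. The closest known reactions are the Madelung closure of anilides that carry an acceptor-stabilised ortho methylene and Tf2O/2-halopyridine amide activation with capture by a tethered π-nucleophile (Bischler–Napieralski type); the untested element is an N-aryl 2-pyridone as the amide. Ring D closes 5-(enolexo)-exo-trig when counted, as in a Madelung reaction, against the departing C12b–O bond (formally 5-endo against C12b=N5+), and the N5-aryl ring, twisted out of the pyridinium plane, holds C13 over the π-face of C12b. No stereocentre is formed. The step needs O-activation of the pyridone in preference to O-triflation of the enol or sulfonylation at N12, which the much higher oxygen nucleophilicity of the pyridone, one equivalent of Tf2O at low temperature and the absence of a strong base should secure, and it needs C- rather than O-attack of the enol, which the five- against seven-membered ring size secures. The product should resist further activation because of its push–pull (vinylogous amide) character and the N12–H···O=C13 hydrogen bond.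

**Compound list**

1 | 2,3,4,9-tetrahydro-1H-pyrido[3,4-b]indol-1-one | O=C1NCCc2c1[nH]c1ccccc21 | starting material
2 | 2,9-dihydro-1H-pyrido[3,4-b]indol-1-one | O=c1[nH]ccc2c3ccccc3[nH]c12 | intermediate
3 | 4-bromo-2-fluorobenzaldehyde | O=Cc1ccc(Br)cc1F | starting material
4 | 4-bromo-2-(1-oxo-1,9-dihydro-2H-pyrido[3,4-b]indol-2-yl)benzaldehyde | O=Cc1ccc(Br)cc1-n1ccc2c3ccccc3[nH]c2c1=O | intermediate
5 | methyl 2-(dimethoxyphosphoryl)-2-methoxyacetate | COC(=O)C(OC)P(=O)(OC)OC | starting material
6 | methyl 3-[4-bromo-2-(1-oxo-1,9-dihydro-2H-pyrido[3,4-b]indol-2-yl)phenyl]-2-methoxyprop-2-enoate (E/Z mixture) | COC(=O)C(OC)=Cc1ccc(Br)cc1-n1ccc2c3ccccc3[nH]c2c1=O | intermediate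
7 | methyl 3-[4-bromo-2-(1-oxo-1,9-dihydro-2H-pyrido[3,4-b]indol-2-yl)phenyl]-2-oxopropanoate | COC(=O)C(=O)Cc1ccc(Br)cc1-n1ccc2c3ccccc3[nH]c2c1=O | intermediate
8 | 2-[5-bromo-2-(3-methoxy-2,3-dioxopropyl)phenyl]-1-{[(trifluoromethyl)sulfonyl]oxy}-9H-pyrido[3,4-b]indol-2-ium trifluoromethanesulfonate | COC(=O)C(=O)Cc1ccc(Br)cc1-[n+]1ccc2c3ccccc3[nH]c2c1OS(=O)(=O)C(F)(F)F.[O-]S(=O)(=O)C(F)(F)F | intermediate (not isolated)
9 | 3-bromo-13-(2-methoxy-2-oxoacetyl)-12,13-dihydropyrido[1,2-a:3,4-b']diindol-5-ium trifluoromethanesulfonate | COC(=O)C(=O)C1c2ccc(Br)cc2-[n+]2ccc3c4ccccc4[nH]c3c12.[O-]S(=O)(=O)C(F)(F)F | intermediate (not isolated)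
10 | methyl 2-(3-bromo-12H-pyrido[1,2-a:3,4-b']diindol-13-yl)-2-oxoacetate | COC(=O)C(=O)c1c2ccc(Br)cc2n2ccc3c4ccccc4[nH]c3c12 | target

**Step count**

Total steps: 5. Longest linear sequence: 5 steps (1 → 2 → 4 → 6 → 7 → 10).

**Steps most likely to fail**

1. Step 5 (proposed new method). The enol oxygen may be sulfonylated instead of the pyridone oxygen, the carbolinium ion may lose N–H to give an unreactive anhydro-base, or the weakly nucleophilic enol may fail to add, so that the activated pyridone is hydrolysed back on work-up. The fallback sets out from aldehyde 4 and comes back at target 10, and it puts the oxalyl group on after ring D is closed. Reductive oxo-amide coupling of the formyl group with the pyridone carbonyl by low-valent titanium (TiCl3, Zn dust, DME, reflux; McMurry-type indole synthesis) should give 3-bromo-12H-pyrido[1,2-a:3,4-b']diindole F1. Its electron-rich C13 should then be acylated by oxalyl chloride (CH2Cl2, 0 °C) to give 2-(3-bromo-12H-pyrido[1,2-a:3,4-b']diindol-13-yl)-2-oxoacetyl chloride F2, which is quenched in the same flask with methanol and triethylamine to give 10.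

2. Step 2. Arylation may also occur at N9 or at the pyridone oxygen, and a second arylation may follow the first. The fallback sets out from lactam 1 and comes back at aldehyde 4, and it blocks N9 while the lactam N–H is still far less acidic. Treatment with NaH (1.0 equiv) and SEMCl (DMF, 0 °C) should give 9-{[2-(trimethylsilyl)ethoxy]methyl}-2,3,4,9-tetrahydro-1H-pyrido[3,4-b]indol-1-one F3. DDQ in dry dioxane should then give 9-{[2-(trimethylsilyl)ethoxy]methyl}-2,9-dihydro-1H-pyrido[3,4-b]indol-1-one F4. SNAr with 3 (K2CO3, DMF, 90 °C) can now occur only at the pyridone and should give 4-bromo-2-(1-oxo-9-{[2-(trimethylsilyl)ethoxy]methyl}-1,9-dihydro-2H-pyrido[3,4-b]indol-2-yl)benzaldehyde F5. TBAF in THF at 60 °C removes the SEM group and gives 4; the group is taken off here because it would hinder the ring closure of step 5.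

3. Step 4. The push–pull enol ether may hydrolyse slowly, so that the forcing acid needed also cleaves the methyl ester or degrades the sensitive arylpyruvate. The fallback sets out from aldehyde 4 and comes back at pyruvate 7, and it replaces acid hydrolysis by fluoride cleavage of a silyl enol ether. Horner–Wadsworth–Emmons reaction of 4 with methyl 2-[(tert-butyldimethylsilyl)oxy]-2-(dimethoxyphosphoryl)acetate (COC(=O)C(O[Si](C)(C)C(C)(C)C)P(=O)(OC)OC; LiHMDS, THF, −78 °C to rt) should give methyl 3-[4-bromo-2-(1-oxo-1,9-dihydro-2H-pyrido[3,4-b]indol-2-yl)phenyl]-2-[(tert-butyldimethylsilyl)oxy]prop-2-enoate F6. CsF with acetic acid in MeCN at 0 °C should then remove the silyl group under nearly neutral conditions to give 7.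

**Further compounds**

F1 | step 5 | 3-bromo-12H-pyrido[1,2-a:3,4-b']diindole | c1c2ccc(Br)cc2n2ccc3c4ccccc4[nH]c3c12
F2 | step 5 | 2-(3-bromo-12H-pyrido[1,2-a:3,4-b']diindol-13-yl)-2-oxoacetyl chloride | ClC(=O)C(=O)c1c2ccc(Br)cc2n2ccc3c4ccccc4[nH]c3c12
F3 | step 2 | 9-{[2-(trimethylsilyl)ethoxy]methyl}-2,3,4,9-tetrahydro-1H-pyrido[3,4-b]indol-1-one | O=C1NCCc2c1n(COCC[Si](C)(C)C)c1ccccc21
F4 | step 2 | 9-{[2-(trimethylsilyl)ethoxy]methyl}-2,9-dihydro-1H-pyrido[3,4-b]indol-1-one | O=c1[nH]ccc2c3ccccc3n(COCC[Si](C)(C)C)c12
F5 | step 2 | 4-bromo-2-(1-oxo-9-{[2-(trimethylsilyl)ethoxy]methyl}-1,9-dihydro-2H-pyrido[3,4-b]indol-2-yl)benzaldehyde | O=Cc1ccc(Br)cc1-n1ccc2c3ccccc3n(COCC[Si](C)(C)C)c2c1=O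
F6 | step 4 | methyl 3-[4-bromo-2-(1-oxo-1,9-dihydro-2H-pyrido[3,4-b]indol-2-yl)phenyl]-2-[(tert-butyldimethylsilyl)oxy]prop-2-enoate | COC(=O)C(O[Si](C)(C)C(C)(C)C)=Cc1ccc(Br)cc1-n1ccc2c3ccccc3[nH]c2c1=O
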